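**Retrosynthetic overview**

1. Terpenoid numbering is used for the decalin (ring A = C1–C5 + C10, ring B = C5–C10, C11 = benzylic CH2). Ring A is a cyclohexene whose C3=C4 double bond lies next to the ring-fusion bond C5–C10, which is a Diels–Alder retron. C5–C10 and C1–C2 are therefore cut together, and ring B (C6–C9) becomes the tether of an open-chain (2Z,8E)-trienoate.
2. The ester on C1 is a traceless activator (Barton decarboxylation). The (Z)-enoate comes from a Still–Gennari olefination at C10, the (E)-diene from Negishi coupling of a C6 alkylzinc with (3E)-4-bromo-3-methylpenta-1,3-diene.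
3. The C8/C9 stereodiad is set on a temporary cyclopentanone (C10, C9, C8, C7, C6) by copper-catalysed asymmetric conjugate methylation of 2-methylcyclopent-2-en-1-one and trans-benzylation of the enolate. Ozonolysis of the silyl enol ether then cuts the C10–C6 bond.
4. The benzyl bromide carries the complete, MOM-protected benzoxazole, built in six steps from 4-methoxybenzene-1,3-diol.
5. Ring order: benzoxazole (step 2), temporary cyclopentanone (step 7, opened in step 9), then rings A and B together in step 16.

Key step: step 16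

Remark: the target is read as the cis-fused decalin (C5 methyl and H10 on the same face; 5R,8S,9R,10S). 4-Methoxybenzene-1,3-diol, 2-methylcyclopent-2-en-1-one and (E)-2,3-dibromobut-2-ene are taken as catalogue compounds.
Abbreviation: Ar = 5-methoxy-6-(methoxymethoxy)-2-methyl-1,3-benzoxazol-7-yl.

**Route**

Step 1
Reactants: 1 4-methoxybenzene-1,3-diol
Product: 2 4-methoxy-6-nitrosobenzene-1,3-diol
Conditions: NaNO2, AcOH/H2O, 0–5 °C
Reagents that add atoms: sodium nitrite, [Na+].[O-]N=O
Why: Electrophilic aromatic nitrosation of a resorcinol should go para to one hydroxyl and ortho to the other (C6), leaving the position between the two hydroxyls free.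

Step 2
Reactants: 2 4-methoxy-6-nitrosobenzene-1,3-diol
Product: 4 5-methoxy-2-methyl-1,3-benzoxazol-6-ol, via aminoresorcinol 3 (not isolated)
Conditions: H2 (1 atm), Pd/C (10 wt% Pd), EtOH, 23 °C; filtration under argon; then MeC(OEt)3, PPTS (cat.), 80 °C
Reagents that add atoms: triethyl orthoacetate, CC(OCC)(OCC)OCC
Why: Hydrogenation of the nitroso group followed by orthoester condensation of the o-aminophenol (benzoxazole synthesis); only the hydroxyl ortho to nitrogen can close the ring.

Step 3
Reactants: 4 5-methoxy-2-methyl-1,3-benzoxazol-6-ol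
Product: 5 6-hydroxy-5-methoxy-2-methyl-1,3-benzoxazole-7-carbaldehyde
Conditions: MgCl2, Et3N, paraformaldehyde, MeCN, 80 °C
Reagents that add atoms: paraformaldehyde (formaldehyde), C=O
Why: Magnesium-phenoxide-directed ortho-formylation of a phenol; C7 is the only free position ortho to the hydroxyl.

Step 4
Reactants: 5 6-hydroxy-5-methoxy-2-methyl-1,3-benzoxazole-7-carbaldehyde
Product: 6 5-methoxy-6-(methoxymethoxy)-2-methyl-1,3-benzoxazole-7-carbaldehyde
Conditions: MOMCl, i-Pr2NEt, CH2Cl2, 0 → 40 °C
Reagents that add atoms: chloromethyl methyl ether, COCCl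
Why: O-Alkylation of the phenol (MOM protection) gives an acetal that should survive bases, hydrides, ozone and heat and can be removed at the end with mild acid.

Step 5
Reactants: 6 5-methoxy-6-(methoxymethoxy)-2-methyl-1,3-benzoxazole-7-carbaldehyde
Product: 7 [5-methoxy-6-(methoxymethoxy)-2-methyl-1,3-benzoxazol-7-yl]methanol
Conditions: NaBH4, MeOH/THF, 0 °C
Reagents that add atoms: none
Why: Borohydride reduction of an aryl aldehyde, which does not touch the benzoxazole.

Step 6
Reactants: 7 [5-methoxy-6-(methoxymethoxy)-2-methyl-1,3-benzoxazol-7-yl]methanol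
Product: 8 7-(bromomethyl)-5-methoxy-6-(methoxymethoxy)-2-methyl-1,3-benzoxazole
Conditions: CBr4, PPh3, CH2Cl2, 0 °C
Reagents that add atoms: carbon tetrabromide, BrC(Br)(Br)Br
Why: Appel bromination under neutral conditions keeps the acid-labile MOM acetal.

Step 7
Reactants: 9 2-methylcyclopent-2-en-1-one; 8 7-(bromomethyl)-5-methoxy-6-(methoxymethoxy)-2-methyl-1,3-benzoxazole
Product: 11 (2R,3S)-2-(ArCH2)-2,3-dimethylcyclopentan-1-one, via magnesium enolate 10 (not isolated)
Conditions: MeMgBr, Cu(OTf)2 (3 mol%), chiral imidazolinium salt (NHC precursor, 4 mol%), Et2O, −30 °C; then 8, DMPU, THF, −30 → 23 °C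
Reagents that add atoms: methylmagnesium bromide, C[Mg]Br
Why: Copper-catalysed asymmetric conjugate addition of a Grignard reagent to a 2-substituted cycloalkenone, then C-alkylation of the regiodefined enolate; the ligand enantiomer is chosen to set C8 (3S), and the benzyl bromide should enter anti to the new C3 methyl, setting the quaternary C9 (2R).

Step 8
Reactants: 11 (2R,3S)-2-(ArCH2)-2,3-dimethylcyclopentan-1-one
Product: 12 silyl enol ether, Ar-CH2-[(1R,5S)-1,5-dimethyl-2-(trimethylsilyloxy)cyclopent-2-en-1-yl]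
Conditions: LiN(SiMe3)2, Me3SiCl, THF, −78 °C
Reagents that add atoms: chlorotrimethylsilane, C[Si](C)(C)Cl
Why: Silyl enol ether formation can only occur toward the CH2 side because the other α-carbon (C9) is quaternary, so one regioisomer should form.

Step 9
Reactants: 12 silyl enol ether
Product: 14 (3R,4S)-3-(ArCH2)-3,4-dimethyloxan-2-one, via hydroxy acid 13 (not isolated)
Conditions: O3, CH2Cl2/MeOH, −78 °C (Sudan Red 7B end point); NaBH4, −78 → 0 °C; aq. citric acid; then PPTS (cat.), toluene, 50 °C
Reagents that add atoms: ozone, [O-][O+]=O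
Why: Ozonolysis of the electron-rich silyl enol ether should be much faster than attack on the arene; reductive work-up and lactonisation open the temporary ring at the C10–C6 bond without touching C8 or C9.

Step 10
Reactants: 14 (3R,4S)-3-(ArCH2)-3,4-dimethyloxan-2-one
Product: 15 (2R,3S)-2-(ArCH2)-2,3-dimethylpentane-1,5-diol
Conditions: LiBH4, THF, 0 → 23 °C
Reagents that add atoms: none
Why: Hydride reduction of a lactone to the diol with a reagent mild enough to leave the benzoxazole intact.

Step 11
Reactants: 15 (2R,3S)-2-(ArCH2)-2,3-dimethylpentane-1,5-diol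
Product: 16 (2R,3S)-2-(ArCH2)-5-iodo-2,3-dimethylpentan-1-ol
Conditions: I2, PPh3, imidazole, CH2Cl2, 0 °C
Reagents that add atoms: iodine, II
Why: Appel iodination should discriminate the unhindered C6 alcohol from the neopentyl C10 alcohol, whose SN2 displacement is blocked by the quaternary C9.

Step 12
Reactants: 16 (2R,3S)-2-(ArCH2)-5-iodo-2,3-dimethylpentan-1-ol
Product: 17 (2R,3S)-2-(ArCH2)-5-iodo-2,3-dimethylpentanal
Conditions: Dess–Martin periodinane, NaHCO3, CH2Cl2, 23 °C
Reagents that add atoms: none
Why: Dess–Martin oxidation of a neopentyl alcohol gives a non-enolisable aldehyde; the primary iodide is inert.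

Step 13
Reactants: 17 (2R,3S)-2-(ArCH2)-5-iodo-2,3-dimethylpentanal
Product: 18 methyl (2Z,4R,5S)-4-(ArCH2)-7-iodo-4,5-dimethylhept-2-enoate
Conditions: (CF3CH2O)2P(O)CH2CO2Me, KN(SiMe3)2, 18-crown-6, THF, −78 °C
Reagents that add atoms: methyl bis(2,2,2-trifluoroethyl)phosphonoacetate, COC(=O)CP(=O)(OCC(F)(F)F)OCC(F)(F)F
Why: Still–Gennari olefination; the electron-poor phosphonate with a dissociated potassium counter-ion should give the (Z)-enoate under kinetic control, also with α-quaternary aldehydes.

Step 14
Reactants: 19 (E)-2,3-dibromobut-2-ene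
Product: 20 (3E)-4-bromo-3-methylpenta-1,3-diene
Conditions: Bu3SnCH=CH2, Pd(PPh3)4 (2 mol%), DMF, 60 °C, threefold excess of 19; product distilled
Reagents that add atoms: tributyl(vinyl)stannane, C=C[Sn](CCCC)(CCCC)CCCC
Why: Stille coupling proceeds with retention of alkene geometry, and the excess of dibromide should limit double coupling.

Step 15
Reactants: 18 methyl (2Z,4R,5S)-4-(ArCH2)-7-iodo-4,5-dimethylhept-2-enoate; 20 (3E)-4-bromo-3-methylpenta-1,3-diene
Product: 22 methyl (2Z,4R,5S,8E)-4-(ArCH2)-4,5,8,9-tetramethylundeca-2,8,10-trienoate, via alkylzinc iodide 21 (not isolated)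
Conditions: Zn dust, LiCl, THF, 40 °C; then 20, Pd(OAc)2 (3 mol%), SPhos (6 mol%), THF, 40 °C
Reagents that add atoms: none
Why: Zinc insertion into the primary iodide tolerates the enoate, and Negishi sp3–sp2 coupling should join C6 to C5 with retention of the (E)-alkenyl bromide geometry.

Step 16
Reactants: 22 methyl (2Z,4R,5S,8E)-4-(ArCH2)-4,5,8,9-tetramethylundeca-2,8,10-trienoate
Product: 23 methyl (1R,4aR,7S,8R,8aS)-8-(ArCH2)-4,4a,7,8-tetramethyl-1,2,4a,5,6,7,8,8a-octahydronaphthalene-1-carboxylate
Conditions: toluene (0.01 M), BHT (0.2 equiv), sealed tube, 165 °C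
Reagents that add atoms: none
Why: Thermal, concerted but asynchronous normal-demand [4+2] cycloaddition; the closest known reaction type is the intramolecular Diels–Alder reaction of (2Z)-2,8,10-trienoates, which gives cis-fused octalins. The C5–C10 bond closes ring B as the tether ring (C6–C9 tether, fused mode imposed by its length) and, with the C1–C2 bond formed in the same event, closes ring A as the cyclohexene that already carries the C3=C4 double bond and the C4 methyl of the target. Suprafacial addition translates alkene geometry into configuration: with the tether endo, the inside C5 methyl of the (8E)-diene and the exo H10 end up cis (C5 R, C10 S), and the (2Z)-ester is then endo too, so the endo preference and the cis-fusion requirement point the same way; the auxiliary C1 centre (ester cis to C9) is erased in step 18. Facial selectivity is controlled by C8 and C9: in the chair-like tether the C8 methyl is equatorial, which places the C9 methyl axial over the diene and the C9 arylmethyl group equatorial and so fixes C5 and C10 relative to C8 and C9 as in the target. The tether-exo transition state that would give the trans-fused isomer has the ester exo and pushes the inside C5 methyl against the axial C9 methyl, so cis/trans selectivity should be secured by both the (Z)-ester and this 1,3-clash. The step also needs cycloaddition to outrun the reversible [1,5]-hydrogen shift of the inside methyl, which the geminal substitution at C9 (Thorpe–Ingold effect), the C4 methyl that favours the s-cis diene, high dilution and BHT are meant to secure.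

Step 17
Reactants: 23 methyl (1R,4aR,7S,8R,8aS)-8-(ArCH2)-4,4a,7,8-tetramethyl-1,2,4a,5,6,7,8,8a-octahydronaphthalene-1-carboxylate
Product: 24 (1R,4aR,7S,8R,8aS)-8-(ArCH2)-4,4a,7,8-tetramethyl-1,2,4a,5,6,7,8,8a-octahydronaphthalene-1-carboxylic acid
Conditions: Me3SnOH, 1,2-dichloroethane, 80 °C; then dilute aq. HCl wash
Reagents that add atoms: trimethyltin hydroxide, C[Sn](C)(C)O
Why: Trimethyltin hydroxide cleaves hindered methyl esters under near-neutral conditions that should spare the benzoxazole and the MOM acetal.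

Step 18
Reactants: 24 (1R,4aR,7S,8R,8aS)-8-(ArCH2)-4,4a,7,8-tetramethyl-1,2,4a,5,6,7,8,8a-octahydronaphthalene-1-carboxylic acid
Product: 26 5-methoxy-6-(methoxymethoxy)-2-methyl-7-{[(1R,2S,4aR,8aS)-1,2,4a,5-tetramethyl-1,2,3,4,4a,7,8,8a-octahydronaphthalen-1-yl]methyl}-1,3-benzoxazole, via thiohydroxamate ester 25 (not isolated)
Conditions: 1-hydroxypyridine-2(1H)-thione, EDC·HCl, DMAP (cat.), CH2Cl2, 23 °C, dark; then t-BuSH, THF, visible light, 23 °C
Reagents that add atoms: none
Why: Barton decarboxylation; the thiohydroxamate ester fragments to the secondary C1 radical, which takes hydrogen from the thiol faster than it can add to the remote alkene or the arene, removing the activating group and its stereocentre.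

Step 19
Reactants: 26 MOM-protected target
Product: 27 5-methoxy-2-methyl-7-{[(1R,2S,4aR,8aS)-1,2,4a,5-tetramethyl-1,2,3,4,4a,7,8,8a-octahydronaphthalen-1-yl]methyl}-1,3-benzoxazol-6-ol (target, CNP0149771.1)
Conditions: HCl (1.25 M in MeOH), THF, 23 °C
Reagents that add atoms: none
Why: Acid-catalysed acetal exchange removes the aryl MOM ether; dilute methanolic acid at ambient temperature should leave the hindered trisubstituted alkene and the benzoxazole untouched.

**Compound list**

1 | 4-methoxybenzene-1,3-diol | COc1ccc(O)cc1O | starting material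
2 | 4-methoxy-6-nitrosobenzene-1,3-diol | COc1cc(N=O)c(O)cc1O | intermediate
3 | 4-amino-6-methoxybenzene-1,3-diol (not isolated) | COc1cc(N)c(O)cc1O | intermediate
4 | 5-methoxy-2-methyl-1,3-benzoxazol-6-ol | COc1cc2nc(C)oc2cc1O | intermediate
5 | 6-hydroxy-5-methoxy-2-methyl-1,3-benzoxazole-7-carbaldehyde | COc1cc2nc(C)oc2c(C=O)c1O | intermediate
6 | 5-methoxy-6-(methoxymethoxy)-2-methyl-1,3-benzoxazole-7-carbaldehyde | COCOc1c(OC)cc2nc(C)oc2c1C=O | intermediate
7 | [5-methoxy-6-(methoxymethoxy)-2-methyl-1,3-benzoxazol-7-yl]methanol | COCOc1c(OC)cc2nc(C)oc2c1CO | intermediate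
8 | 7-(bromomethyl)-5-methoxy-6-(methoxymethoxy)-2-methyl-1,3-benzoxazole | COCOc1c(OC)cc2nc(C)oc2c1CBr | intermediate
9 | 2-methylcyclopent-2-en-1-one | CC1=CCCC1=O | starting material
10 | bromomagnesium (3S)-2,3-dimethylcyclopent-1-en-1-olate (not isolated) | CC1=C(O[Mg]Br)CC[C@@H]1C | intermediate
11 | (2R,3S)-2-{[5-methoxy-6-(methoxymethoxy)-2-methyl-1,3-benzoxazol-7-yl]methyl}-2,3-dimethylcyclopentan-1-one | COCOc1c(OC)cc2nc(C)oc2c1C[C@]3(C)[C@@H](C)CCC3=O | intermediate
12 | 7-{[(1R,5S)-1,5-dimethyl-2-(trimethylsilyloxy)cyclopent-2-en-1-yl]methyl}-5-methoxy-6-(methoxymethoxy)-2-methyl-1,3-benzoxazole | COCOc1c(OC)cc2nc(C)oc2c1C[C@]3(C)[C@@H](C)CC=C3O[Si](C)(C)C | intermediate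
13 | (2R,3S)-5-hydroxy-2-{[5-methoxy-6-(methoxymethoxy)-2-methyl-1,3-benzoxazol-7-yl]methyl}-2,3-dimethylpentanoic acid (not isolated) | COCOc1c(OC)cc2nc(C)oc2c1C[C@](C(O)=O)(C)[C@@H](C)CCO | intermediate
14 | (3R,4S)-3-{[5-methoxy-6-(methoxymethoxy)-2-methyl-1,3-benzoxazol-7-yl]methyl}-3,4-dimethyloxan-2-one | COCOc1c(OC)cc2nc(C)oc2c1C[C@]3(C)[C@@H](C)CCOC3=O | intermediate
15 | (2R,3S)-2-{[5-methoxy-6-(methoxymethoxy)-2-methyl-1,3-benzoxazol-7-yl]methyl}-2,3-dimethylpentane-1,5-diol | COCOc1c(OC)cc2nc(C)oc2c1C[C@](CO)(C)[C@@H](C)CCO | intermediate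
16 | (2R,3S)-5-iodo-2-{[5-methoxy-6-(methoxymethoxy)-2-methyl-1,3-benzoxazol-7-yl]methyl}-2,3-dimethylpentan-1-ol | COCOc1c(OC)cc2nc(C)oc2c1C[C@](CO)(C)[C@@H](C)CCI | intermediate
17 | (2R,3S)-5-iodo-2-{[5-methoxy-6-(methoxymethoxy)-2-methyl-1,3-benzoxazol-7-yl]methyl}-2,3-dimethylpentanal | COCOc1c(OC)cc2nc(C)oc2c1C[C@](C=O)(C)[C@@H](C)CCI | intermediate
18 | methyl (2Z,4R,5S)-7-iodo-4-{[5-methoxy-6-(methoxymethoxy)-2-methyl-1,3-benzoxazol-7-yl]methyl}-4,5-dimethylhept-2-enoate | COCOc1c(OC)cc2nc(C)oc2c1C[C@](/C=C\C(=O)OC)(C)[C@@H](C)CCI | intermediate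
19 | (E)-2,3-dibromobut-2-ene | C/C(Br)=C(Br)/C | starting material
20 | (3E)-4-bromo-3-methylpenta-1,3-diene | C=C/C(C)=C(C)/Br | intermediate
21 | alkylzinc iodide of 18: methyl (2Z,4R,5S)-7-(iodozincio)-4-{[5-methoxy-6-(methoxymethoxy)-2-methyl-1,3-benzoxazol-7-yl]methyl}-4,5-dimethylhept-2-enoate (not isolated) | COCOc1c(OC)cc2nc(C)oc2c1C[C@](/C=C\C(=O)OC)(C)[C@@H](C)CC[Zn]I | intermediate
22 | methyl (2Z,4R,5S,8E)-4-{[5-methoxy-6-(methoxymethoxy)-2-methyl-1,3-benzoxazol-7-yl]methyl}-4,5,8,9-tetramethylundeca-2,8,10-trienoate | COCOc1c(OC)cc2nc(C)oc2c1C[C@](/C=C\C(=O)OC)(C)[C@@H](C)CC/C(C)=C(C)/C=C | intermediate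
23 | methyl (1R,4aR,7S,8R,8aS)-8-{[5-methoxy-6-(methoxymethoxy)-2-methyl-1,3-benzoxazol-7-yl]methyl}-4,4a,7,8-tetramethyl-1,2,4a,5,6,7,8,8a-octahydronaphthalene-1-carboxylate | COCOc1c(OC)cc2nc(C)oc2c1C[C@]3(C)[C@@H](C)CC[C@@]4(C)C(C)=CC[C@@H](C(=O)OC)[C@@H]34 | intermediate
24 | (1R,4aR,7S,8R,8aS)-8-{[5-methoxy-6-(methoxymethoxy)-2-methyl-1,3-benzoxazol-7-yl]methyl}-4,4a,7,8-tetramethyl-1,2,4a,5,6,7,8,8a-octahydronaphthalene-1-carboxylic acid | COCOc1c(OC)cc2nc(C)oc2c1C[C@]3(C)[C@@H](C)CC[C@@]4(C)C(C)=CC[C@@H](C(O)=O)[C@@H]34 | intermediate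
25 | 2-thioxopyridin-1(2H)-yl ester of 24 (not isolated) | COCOc1c(OC)cc2nc(C)oc2c1C[C@]3(C)[C@@H](C)CC[C@@]4(C)C(C)=CC[C@@H](C(=O)ON5C=CC=CC5=S)[C@@H]34 | intermediate
26 | 5-methoxy-6-(methoxymethoxy)-2-methyl-7-{[(1R,2S,4aR,8aS)-1,2,4a,5-tetramethyl-1,2,3,4,4a,7,8,8a-octahydronaphthalen-1-yl]methyl}-1,3-benzoxazole | COCOc1c(OC)cc2nc(C)oc2c1C[C@]3(C)[C@@H](C)CC[C@@]4(C)C(C)=CCC[C@@H]34 | intermediate
27 | 5-methoxy-2-methyl-7-{[(1R,2S,4aR,8aS)-1,2,4a,5-tetramethyl-1,2,3,4,4a,7,8,8a-octahydronaphthalen-1-yl]methyl}-1,3-benzoxazol-6-ol | COc1cc2nc(C)oc2c(C[C@]2(C)[C@@H](C)CC[C@@]3(C)C(C)=CCC[C@@H]23)c1O | target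

**Step count and risks**

Total step count: 19. Longest linear sequence: 18 steps (steps 1–13 and 15–19, from compound 1).

Steps most likely to fail:

1. Step 16. The cycloaddition may be too slow: the (Z)-ester is twisted out of conjugation by the neighbouring quaternary C9, and the diene must reach an s-cis geometry with a methyl group inside. The reversible [1,5]-hydrogen shift of that methyl, diene polymerisation, or leakage through the tether-exo (trans-fused) transition state would then erode the outcome. The fallback sets out from 17 and comes back at 26. Horner–Wadsworth–Emmons reaction of 17 with diethyl [(phenylsulfonyl)methyl]phosphonate (NaH, THF, 0 °C) should give the (E)-vinyl sulfone F1, whose activating group does not depend on coplanarity. Zinc insertion and Negishi coupling with 20, as in step 15, should give the sulfonyl triene F2. Heating (toluene, 130 °C) should give the cis-fused cycloadduct sulfone F3; here the tether-endo transition state is favoured on steric grounds alone (inside C5 methyl against axial C9 methyl in the trans-fused alternative), with the sulfonyl group exo. Reductive desulfonylation (Na(Hg), Na2HPO4, MeOH/THF, −20 °C) then gives 26 directly, bypassing 23 to 25.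

2. Step 7. Enantio-induction in the conjugate addition to the five-membered enone may be insufficient, or C-alkylation of the magnesium enolate by the doubly ortho-substituted benzyl bromide may be sluggish, with proton transfer and O-alkylation competing. The fallback sets out from 9 and comes back at 11. Me2CuLi and Me3SiCl (Et2O, −78 °C) give the racemic silyl enol ether F4. MeLi (THF, 0 °C) releases the lithium enolate, which is benzylated by 8 (DMPU, −78 → 0 °C) trans to the C3 methyl. This gives racemic 11, that is 11 together with the enantiomeric ketone F5, and preparative chromatography on a chiral stationary phase (cellulose tris(3,5-dimethylphenylcarbamate)) separates 11.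

3. Step 15. Coupling at the electron-rich, fully substituted C–Br bond of 20 may be sluggish, so that protodezincation and homocoupling of the zinc reagent compete, and volatile 20 may be lost by evaporation or polymerisation. The fallback sets out from 18 and comes back at 22, with the order of the two cross-couplings reversed. The zinc reagent 21 made from 18 is coupled with a threefold excess of the more electrophilic dibromide 19 (PdCl2(dppf), THF, 40 °C) to give the alkenyl bromide F6. The vinyl group is then added last by Stille coupling with Bu3SnCH=CH2 (Pd(PPh3)4, CuI, DMF, 50 °C), giving 22 without 20 ever being handled.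

Further compounds
F1 | step 16 | (E)-vinyl sulfone, {[(1E,3R,4S)-6-iodo-3-(ArCH2)-3,4-dimethylhex-1-en-1-yl]sulfonyl}benzene | COCOc1c(OC)cc2nc(C)oc2c1C[C@](/C=C/S(=O)(=O)c3ccccc3)(C)[C@@H](C)CCI
F2 | step 16 | sulfonyl triene, {[(1E,3R,4S,7E)-3-(ArCH2)-3,4,7,8-tetramethyldeca-1,7,9-trien-1-yl]sulfonyl}benzene | COCOc1c(OC)cc2nc(C)oc2c1C[C@](/C=C/S(=O)(=O)c3ccccc3)(C)[C@@H](C)CC/C(C)=C(C)/C=C
F3 | step 16 | cis-fused cycloadduct sulfone, the C1-phenylsulfonyl derivative of 26 with sulfonyl cis to H10 | COCOc1c(OC)cc2nc(C)oc2c1C[C@]3(C)[C@@H](C)CC[C@@]4(C)C(C)=CC[C@H](S(=O)(=O)c5ccccc5)[C@@H]34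
F4 | step 7 | racemic silyl enol ether, [(2,3-dimethylcyclopent-1-en-1-yl)oxy]trimethylsilane | CC1=C(O[Si](C)(C)C)CCC1C
F5 | step 7 | enantiomeric ketone, (2S,3R)-2-(ArCH2)-2,3-dimethylcyclopentan-1-one | COCOc1c(OC)cc2nc(C)oc2c1C[C@@]3(C)[C@H](C)CCC3=O
F6 | step 15 | alkenyl bromide, methyl (2Z,4R,5S,8E)-9-bromo-4-(ArCH2)-4,5,8-trimethyldeca-2,8-dienoate | COCOc1c(OC)cc2nc(C)oc2c1C[C@](/C=C\C(=O)OC)(C)[C@@H](C)CC/C(C)=C(C)/Br
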